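A direct plan would add a prenylbarium reagent to furan-3-carbaldehyde A1 to obtain the racemic carbinol A2, would esterify A2 with an activated (2R)-2-methylbutanoyl donor under a ruthenium/isothiourea dynamic kinetic resolution to reach ester A3, and would end with iridium-catalysed C–H borylation of A3 and Suzuki coupling with unprotected bromohydroquinone A4.
Weakest would be the dynamic kinetic esterification of A2: it would have to set the carbinol centre on a racemate with an α-branched, stereogenic acyl donor, a combination without precedent in which racemisation, acyl transfer and the integrity of the acid α-centre must all cooperate.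
Second would be the late borylation/Suzuki sequence on the finished ester A3: the choice between the two furan α-positions would rest on sterics alone, the 2-furyl boronate would be prone to protodeboronation, and the air-sensitive free hydroquinone A4 and the furylic ester would meet aqueous base and palladium in the last step.
Third would be the carbonyl prenylation of aldehyde A1: it would need cryogenic reactive barium, would have to control α- against γ-attack, and would give a racemate, so the only new stereocentre would be made without control and corrected afterwards.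

Retrosynthetic overview. Locants: furan O1, C2, C3 (bearing the side-chain carbinol carbon C1'), C4, C5 (bearing the aryl ring). The furan would not be bought: it would be closed last by forming O1–C5 through 5-endo-dig addition of a primary hydroxyl (on the future C2) to an aryl alkyne (future C4–C5).
An epoxide spans the future C3 and C1'; on cyclisation its C3–O bond opens to aromatise the ring and its oxygen stays on C1' as the free (R)-carbinol, so one cycloisomerisation builds the ring, fixes the 3,5-pattern and releases the stereocentre.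
The epoxy alcohol would come from Sharpless epoxidation of a planar, achiral (E)-2-alkynyl allylic alcohol: C1' is set by reagent control, with no racemate, no resolution and no carbonyl prenylation (prenyl enters as an electrophile toward an acetylide).
The enynol would be assembled from propargyl alcohol, prenyl bromide and a silyl-protected 2-ethynylhydroquinone; the aryl–carbon bond is made on a simple aryl bromide, never on a furan, and the phenols stay masked until the last step.
Ring order: benzene ring bought, furan ring formed in step 7 after all carbons are in place; esterification and desilylation finish.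
Key step: step 7

Remark: (2R)-2-methylbutanoic acid and both enantiomers of diisopropyl tartrate are taken as commercial single enantiomers.

Step 1
Reactants: 1 2-bromobenzene-1,4-diol
Product: 2 2-bromo-1,4-bis(triisopropylsilyloxy)benzene
Conditions: i-Pr3SiCl (2.4 equiv), imidazole (5 equiv), DMF, 40 °C
Reagents that add atoms: chlorotriisopropylsilane, CC(C)[Si](Cl)(C(C)C)C(C)C
Why: Silylation of both phenols with a silyl chloride and imidazole should give ethers that survive methanolic carbonate and the palladium, ruthenium, titanium and gold steps, and that fall to buffered fluoride at the end.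

Step 2
Reactants: 2 2-bromo-1,4-bis(triisopropylsilyloxy)benzene; 3 ethynyltrimethylsilane
Product: 5 2-ethynyl-1,4-bis(triisopropylsilyloxy)benzene, via trimethylsilyl alkyne 4 (not isolated)
Conditions: Pd(PhCN)2Cl2 (3 mol %), [HP(t-Bu)3]BF4 (6 mol %), CuI (2 mol %), i-Pr2NH, dioxane, rt; filter through Celite, concentrate; then K2CO3 (0.5 equiv), MeOH/THF 1:1, rt
Reagents that add atoms: none
Why: Sonogashira coupling of the hindered, electron-rich aryl bromide should proceed at room temperature with the bulky trialkylphosphine, and methanolic carbonate, applied to the crude alkynylsilane once the ammonium salt has been filtered off, should protodesilylate it without touching the aryl silyl ethers.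

Step 3
Reactants: 6 prop-2-yn-1-ol; 7 1-bromo-3-methylbut-2-ene (prenyl bromide)
Product: 8 6-methylhept-5-en-2-yn-1-ol
Conditions: CuI (10 mol %), K2CO3 (1.5 equiv), n-Bu4NBr (10 mol %), DMF, rt
Reagents that add atoms: none
Why: Copper-catalysed coupling of a terminal alkyne with an allylic bromide should give the skipped enyne, the copper acetylide attacking the unhindered primary carbon of prenyl bromide and not the carbon that would become quaternary.

Step 4
Reactants: 8 6-methylhept-5-en-2-yn-1-ol
Product: 10 (2Z)-2-iodo-6-methylhepta-2,5-dien-1-ol, via alkenylstannane 9 (not isolated)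
Conditions: [(C5Me5)RuCl]4 (2.5 mol %), n-Bu3SnH (1.1 equiv), CH2Cl2, rt; then I2 (1.15 equiv), 0 °C; aq Na2S2O3
Reagents that add atoms: tributyltin hydride, CCCC[SnH](CCCC)CCCC (tin only in 9); iodine, II
Why: Hydroxyl-directed ruthenium-catalysed trans-hydrostannation should place tin on the alkyne carbon next to the hydroxymethyl group and hydrogen trans to it, and iododestannylation with retention should give the (Z)-iodide in which the hydroxymethyl group and the chain are trans.

Step 5
Reactants: 10 (2Z)-2-iodo-6-methylhepta-2,5-dien-1-ol; 5 2-ethynyl-1,4-bis(triisopropylsilyloxy)benzene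
Product: 11 (2E)-2-{[2,5-bis(triisopropylsilyloxy)phenyl]ethynyl}-6-methylhepta-2,5-dien-1-ol
Conditions: Pd(PPh3)2Cl2 (2 mol %), CuI (4 mol %), Et3N, THF, rt
Reagents that add atoms: none
Why: Sonogashira coupling of an alkenyl iodide runs at room temperature with retention of the double-bond geometry and tolerates the free allylic hydroxyl.

Step 6
Reactants: 11 (2E)-2-{[2,5-bis(triisopropylsilyloxy)phenyl]ethynyl}-6-methylhepta-2,5-dien-1-ol
Product: 12 [(2R,3R)-2-{[2,5-bis(triisopropylsilyloxy)phenyl]ethynyl}-3-(3-methylbut-2-en-1-yl)oxiran-2-yl]methanol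
Conditions: Ti(OiPr)4 (0.2 equiv), diisopropyl D-(−)-tartrate (0.24 equiv), t-BuOOH (2 equiv, in decane), 4 Å MS, CH2Cl2, −20 °C
Reagents that add atoms: tert-butyl hydroperoxide, CC(C)(C)OO
Why: Sharpless asymmetric epoxidation touches only the allylic double bond (the prenyl alkene and the alkyne are not directed by the hydroxyl), and the D-tartrate catalyst, which gives the (2R,3R)-epoxy alcohol from simple (E)-allylic alcohols, should by the same facial preference make both oxirane carbons (R) here, so the future carbinol centre is set by reagent control.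

Step 7
Reactants: 12 [(2R,3R)-2-{[2,5-bis(triisopropylsilyloxy)phenyl]ethynyl}-3-(3-methylbut-2-en-1-yl)oxiran-2-yl]methanol
Product: 13 (1R)-1-{5-[2,5-bis(triisopropylsilyloxy)phenyl]furan-3-yl}-4-methylpent-3-en-1-ol
Conditions: Au(PPh3)(NTf2) (2 mol %), THF, 4 Å MS, 0 °C → rt; Et3N quench
Reagents that add atoms: none
Why: Proposed new method: the cationic monovalent gold catalyst should activate the aryl alkyne, the primary hydroxyl should add 5-endo-dig to the aryl-bearing alkyne carbon (the only ring closure, forming O1–C5), and protodeauration should give a 2,3-dihydrofuran (C2 and C3 still sp3) whose enol ether pushes open the C3–O bond of the spiro-epoxide, so that loss of a C2 proton aromatises the ring and leaves the epoxide oxygen on C1' as the free carbinol. The closest known reaction types are the gold- or silver-catalysed dehydrative cyclisation of 3-alkyne-1,2-diols to furans, the palladium-catalysed furan formation from 2-methoxy-3-alkyn-1-ols, and the gold-catalysed isomerisation of alkynyl oxiranes to furans; the difference here is that the leaving oxygen is an epoxide oxygen that stays in the molecule. No stereocentre is formed: C1' was set in step 6 and its C–O bond is never broken, so (R) is carried over, while the quaternary epoxide centre is erased on aromatisation. The step needs hydroxyl attack to beat attack of the epoxide oxygen (which would give the isomeric 4-hydroxymethyl-5-alkyl furan), attack of the prenyl alkene on the alkyne, and ionisation of the propargylic epoxide; the free, unhindered hydroxyl held 5-endo to an alkyne polarised by the electron-rich aryl group, the coordinating solvent, the low temperature and the non-acidic catalyst should secure this.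

Step 8
Reactants: 13 (1R)-1-{5-[2,5-bis(triisopropylsilyloxy)phenyl]furan-3-yl}-4-methylpent-3-en-1-ol; 14 (2R)-2-methylbutanoic acid
Product: 15 (1R)-1-{5-[2,5-bis(triisopropylsilyloxy)phenyl]furan-3-yl}-4-methylpent-3-en-1-yl (2R)-2-methylbutanoate
Conditions: DCC (1.3 equiv), DMAP (0.1 equiv), CH2Cl2, 0 °C → rt
Reagents that add atoms: none
Why: Steglich esterification acylates the carbinol oxygen without breaking its C–O bond (retention at C1') and, at low temperature with catalytic DMAP, should not enolise the α-centre of the acid.

Step 9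
Reactants: 15 (1R)-1-{5-[2,5-bis(triisopropylsilyloxy)phenyl]furan-3-yl}-4-methylpent-3-en-1-yl (2R)-2-methylbutanoate
Product: 16 (1R)-1-[5-(2,5-dihydroxyphenyl)furan-3-yl]-4-methylpent-3-en-1-yl (2R)-2-methylbutanoate
Conditions: n-Bu4NF (2.5 equiv), AcOH (2.5 equiv), THF, 0 °C, Ar; pH 5 phosphate buffer work-up
Reagents that add atoms: none
Why: Fluoride cleaves aryl silyl ethers quickly, and the acetic acid buffer should keep the medium from hydrolysing the ester or promoting air oxidation of the hydroquinone.

Compound list
1 | 2-bromobenzene-1,4-diol | Oc1ccc(O)c(Br)c1 | starting material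
2 | 2-bromo-1,4-bis(triisopropylsilyloxy)benzene | Brc1cc(O[Si](C(C)C)(C(C)C)C(C)C)ccc1O[Si](C(C)C)(C(C)C)C(C)C | intermediate
3 | ethynyltrimethylsilane | C#C[Si](C)(C)C | starting material
4 | {[2,5-bis(triisopropylsilyloxy)phenyl]ethynyl}trimethylsilane | C[Si](C)(C)C#Cc1cc(O[Si](C(C)C)(C(C)C)C(C)C)ccc1O[Si](C(C)C)(C(C)C)C(C)C | intermediate (not isolated)
5 | 2-ethynyl-1,4-bis(triisopropylsilyloxy)benzene | C#Cc1cc(O[Si](C(C)C)(C(C)C)C(C)C)ccc1O[Si](C(C)C)(C(C)C)C(C)C | intermediate
6 | prop-2-yn-1-ol | C#CCO | starting material
7 | 1-bromo-3-methylbut-2-ene | CC(C)=CCBr | starting material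
8 | 6-methylhept-5-en-2-yn-1-ol | CC(C)=CCC#CCO | intermediate
9 | (2Z)-6-methyl-2-(tributylstannyl)hepta-2,5-dien-1-ol | OC/C(=C/CC=C(C)C)[Sn](CCCC)(CCCC)CCCC | intermediate (not isolated)
10 | (2Z)-2-iodo-6-methylhepta-2,5-dien-1-ol | OC/C(I)=C/CC=C(C)C | intermediate
11 | (2E)-2-{[2,5-bis(triisopropylsilyloxy)phenyl]ethynyl}-6-methylhepta-2,5-dien-1-ol | OC/C(C#Cc1cc(O[Si](C(C)C)(C(C)C)C(C)C)ccc1O[Si](C(C)C)(C(C)C)C(C)C)=C/CC=C(C)C | intermediate
12 | [(2R,3R)-2-{[2,5-bis(triisopropylsilyloxy)phenyl]ethynyl}-3-(3-methylbut-2-en-1-yl)oxiran-2-yl]methanol | OC[C@@]1(C#Cc2cc(O[Si](C(C)C)(C(C)C)C(C)C)ccc2O[Si](C(C)C)(C(C)C)C(C)C)O[C@@H]1CC=C(C)C | intermediate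
13 | (1R)-1-{5-[2,5-bis(triisopropylsilyloxy)phenyl]furan-3-yl}-4-methylpent-3-en-1-ol | O[C@H](CC=C(C)C)c1coc(-c2cc(O[Si](C(C)C)(C(C)C)C(C)C)ccc2O[Si](C(C)C)(C(C)C)C(C)C)c1 | intermediate
14 | (2R)-2-methylbutanoic acid | CC[C@@H](C)C(=O)O | starting material
15 | (1R)-1-{5-[2,5-bis(triisopropylsilyloxy)phenyl]furan-3-yl}-4-methylpent-3-en-1-yl (2R)-2-methylbutanoate | CC[C@@H](C)C(=O)O[C@H](CC=C(C)C)c1coc(-c2cc(O[Si](C(C)C)(C(C)C)C(C)C)ccc2O[Si](C(C)C)(C(C)C)C(C)C)c1 | intermediate
16 | (1R)-1-[5-(2,5-dihydroxyphenyl)furan-3-yl]-4-methylpent-3-en-1-yl (2R)-2-methylbutanoate | CC[C@@H](C)C(=O)O[C@H](CC=C(C)C)c1coc(-c2cc(O)ccc2O)c1 | target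

Total step count: 9. Longest linear sequence: 7 (steps 3 to 9).

Steps most likely to fail

Step 7 (Proposed new method). The cyclisation could be diverted by attack of the epoxide oxygen or of the prenyl alkene on the activated alkyne, or by acid-triggered opening of the propargylic epoxide before the hydroxyl has added. The fallback uses known chemistry, sets out from enynol 11 and returns at 15. Sharpless epoxidation of 11 with diisopropyl L-(+)-tartrate would give the enantiomeric epoxy alcohol [(2S,3S)-2-{[2,5-bis(triisopropylsilyloxy)phenyl]ethynyl}-3-(3-methylbut-2-en-1-yl)oxiran-2-yl]methanol F1. Opening of F1 with acid 14 and Ti(OiPr)4 (titanium-assisted attack of the carboxylate at the epoxide carbon remote from the hydroxymethyl group, with inversion) would install the ester and the (R) centre in (2S,3R)-2-{[2,5-bis(triisopropylsilyloxy)phenyl]ethynyl}-1,2-dihydroxy-6-methylhept-5-en-3-yl (2R)-2-methylbutanoate F2. The well-precedented dehydrative cyclisation of this 3-alkyne-1,2-diol (AgNO3 on silica gel, or the gold catalyst of step 7), in which only the primary hydroxyl can cyclise, would then give 15.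

Step 6. Epoxidation of the alkyne-conjugated, electron-poor double bond could be slow and poorly face-selective, and the titanium alkoxide could open the propargylic epoxide once it has formed. The fallback takes the stereocentre from the chiral pool, sets out from alkyne 5 and returns at 13. Copper-catalysed opening of commercial methyl (2R)-oxirane-2-carboxylate with 2-methylprop-1-enylmagnesium bromide (CuI, THF, −40 °C) would give methyl (2R)-2-hydroxy-5-methylhex-4-enoate F3. Silylation (Et3SiCl, imidazole) would give methyl (2R)-5-methyl-2-(triethylsilyloxy)hex-4-enoate F4, and chloromethyllithium (ICH2Cl, MeLi·LiBr, −78 °C) would give (3R)-1-chloro-6-methyl-3-(triethylsilyloxy)hept-5-en-2-one F5. Addition of the lithium acetylide of 5 and warming would close 2-{[2,5-bis(triisopropylsilyloxy)phenyl]ethynyl}-2-[(1R)-4-methyl-1-(triethylsilyloxy)pent-3-en-1-yl]oxirane F6 (both epimers at the oxirane carbon serve). The known gold-catalysed isomerisation of alkynyl oxiranes to furans (AuCl3, MeCN) would give triethyl({(1R)-1-[5-(2,5-bis(triisopropylsilyloxy)phenyl)furan-3-yl]-4-methylpent-3-en-1-yl}oxy)silane F7, and pyridinium p-toluenesulfonate in MeOH would remove the alkyl silyl ether selectively to give 13.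

Step 4. Tin could be delivered to the distal alkyne carbon if the hydroxyl direction is weak on this skipped enyne, and iodine could add to the trisubstituted alkene during destannylation. The fallback builds the trisubstituted alkene from an α-keto ester, sets out from alkyne 5 and returns at 11. 4-Methylpent-3-enylmagnesium bromide and diethyl oxalate (THF, −78 °C) would give ethyl 6-methyl-2-oxohept-5-enoate F8. Tf2O with i-Pr2NEt would give the enol triflate ethyl (2Z)-6-methyl-2-(trifluoromethanesulfonyloxy)hepta-2,5-dienoate F9, the isomer with the chain cis to the triflate being favoured by allylic strain. Sonogashira coupling with 5 would give ethyl (2E)-2-{[2,5-bis(triisopropylsilyloxy)phenyl]ethynyl}-6-methylhepta-2,5-dienoate F10, and i-Bu2AlH (CH2Cl2, −78 °C) would reduce the ester to 11.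

Further compounds
F1 | step 7 | [(2S,3S)-2-{[2,5-bis(triisopropylsilyloxy)phenyl]ethynyl}-3-(3-methylbut-2-en-1-yl)oxiran-2-yl]methanol | OC[C@]1(C#Cc2cc(O[Si](C(C)C)(C(C)C)C(C)C)ccc2O[Si](C(C)C)(C(C)C)C(C)C)O[C@H]1CC=C(C)C
F2 | step 7 | (2S,3R)-2-{[2,5-bis(triisopropylsilyloxy)phenyl]ethynyl}-1,2-dihydroxy-6-methylhept-5-en-3-yl (2R)-2-methylbutanoate | CC[C@@H](C)C(=O)O[C@H](CC=C(C)C)[C@@](O)(CO)C#Cc1cc(O[Si](C(C)C)(C(C)C)C(C)C)ccc1O[Si](C(C)C)(C(C)C)C(C)C
F3 | step 6 | methyl (2R)-2-hydroxy-5-methylhex-4-enoate | COC(=O)[C@H](O)CC=C(C)C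
F4 | step 6 | methyl (2R)-5-methyl-2-(triethylsilyloxy)hex-4-enoate | COC(=O)[C@H](O[Si](CC)(CC)CC)CC=C(C)C
F5 | step 6 | (3R)-1-chloro-6-methyl-3-(triethylsilyloxy)hept-5-en-2-one | ClCC(=O)[C@H](O[Si](CC)(CC)CC)CC=C(C)C
F6 | step 6 | 2-{[2,5-bis(triisopropylsilyloxy)phenyl]ethynyl}-2-[(1R)-4-methyl-1-(triethylsilyloxy)pent-3-en-1-yl]oxirane | CC(C)=CC[C@@H](O[Si](CC)(CC)CC)C1(CO1)C#Cc2cc(O[Si](C(C)C)(C(C)C)C(C)C)ccc2O[Si](C(C)C)(C(C)C)C(C)C
F7 | step 6 | triethyl({(1R)-1-[5-(2,5-bis(triisopropylsilyloxy)phenyl)furan-3-yl]-4-methylpent-3-en-1-yl}oxy)silane | CC(C)=CC[C@@H](O[Si](CC)(CC)CC)c1coc(-c2cc(O[Si](C(C)C)(C(C)C)C(C)C)ccc2O[Si](C(C)C)(C(C)C)C(C)C)c1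
F8 | step 4 | ethyl 6-methyl-2-oxohept-5-enoate | CCOC(=O)C(=O)CCC=C(C)C
F9 | step 4 | ethyl (2Z)-6-methyl-2-(trifluoromethanesulfonyloxy)hepta-2,5-dienoate | CCOC(=O)/C(OS(=O)(=O)C(F)(F)F)=C/CC=C(C)C
F10 | step 4 | ethyl (2E)-2-{[2,5-bis(triisopropylsilyloxy)phenyl]ethynyl}-6-methylhepta-2,5-dienoate | CCOC(=O)/C(C#Cc1cc(O[Si](C(C)C)(C(C)C)C(C)C)ccc1O[Si](C(C)C)(C(C)C)C(C)C)=C/CC=C(C)C
A1 | direct plan | furan-3-carbaldehyde | O=Cc1ccoc1
A2 | direct plan | rac-1-(furan-3-yl)-4-methylpent-3-en-1-ol | CC(C)=CCC(O)c1ccoc1
A3 | direct plan | (1R)-1-(furan-3-yl)-4-methylpent-3-en-1-yl (2R)-2-methylbutanoate | CC[C@@H](C)C(=O)O[C@H](CC=C(C)C)c1ccoc1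
A4 | direct plan | 2-bromobenzene-1,4-diol | Oc1ccc(O)c(Br)c1
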